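G goes slowly here: in Wednesday's, G halves by the step to G.Q alone, Q as charged, in 12 h, and by the step to J alone in 27 h.

    G + Q → G.Q (k1 = 0.197 M⁻¹ h⁻¹)
    G → J (k2 = 0.0261 h⁻¹)
    2 G → G2 (k3 = 0.0763 M⁻¹ h⁻¹)
    G + G.Q → G.G.Q (k4 = 0.0224 M⁻¹ h⁻¹)
    2 Q → Q2 (k5 = 0.0538 M⁻¹ h⁻¹)

the same everywhere: time 25 h
- Saturday's: G 0.20 M (fed, over 10 h); Q 0.300 M; all else is in the flask from the start; the feed brings no volume worth counting
- Wednesday's: G 0.20 M; Q 0.300 M; everything together at the start
- Sunday's: G 0.20 M; Q 0.300 M (fed, over 2.5 h); all else is in the flask from the start; the feed brings no volume worth counting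
- Friday's: G 0.20 M; Q 0.300 M (fed, over 10 h); all else is in the flask from the start; the feed brings no volume worth counting

- a species is counted by the G in it: one G2 or G.G.Q counts as two
- two of one species on the left: rate k times its square, two consumed each time
- run time (Saturday's): 25 h

* the flask that comes out highest in amount of G.Q, in percent of the G charged, or "all alike" when all lie within 1.5 percentage points (Saturday's / Wednesday's / Sunday's / Friday's / all alike)
* G.Q at the end, in percent of the G charged, Saturday's
* G.Q at the end, in percent of the G charged, Wednesday's
* G.Q at the end, in percent of the G charged, Sunday's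
* G.Q at the end, in percent of the G charged, Friday's

G, at 0.20 M, is less than Q at 0.300 M, so I took G as the limiting reagent and kept the books on it for Wednesday's. I replaced each curve by its mean. Counting the dimerisation of Q and no other loss, I reckoned Q at a mean of 0.220 M over the run. G.Q holds some Q too. For that I took off one part in 5 of the G charge, a rough guess, which left 0.180 M. For G I took the middle between charge and nothing, 0.100 M. At those means I reckoned G leaving at 0.0355 h⁻¹ into G.Q, 0.0261 h⁻¹ into J and 0.0153 h⁻¹ into G2, together 0.0768 h⁻¹.

The G.Q share, the part of G's loss at mean levels that goes into G.Q (its selectivity), was 46.2%. Over 25 h at that total rate, I reckoned 85.3% of the G lost. My ledger for Wednesday's read: G.Q 39.4%, J 29.0%, G2 17.0%, G unspent 14.7%. The books closed at 100%. I booked nothing to G.G.Q, since the half-life of G.Q by that step alone in Wednesday's, 150 h, is longer than the run of 25 h. I closed no books for the fed flasks.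

The forecast put Wednesday's highest at 40%, then Sunday's at 38%, Saturday's at 35.4% and Friday's at 32.5%. Its ground for Wednesday's was: “all in at once gives the greatest overlap”. My 39.4% for that flask was lower than its figure.

Wednesday's came out highest at 40.1%, then Sunday's at 37.9%, Saturday's at 35.4% and Friday's at 32.2%. In Wednesday's, the share of 46.2% had booked 39.4% of G.Q. G stood at 15.2% against my 14.7%, G2 at 16.3% against 17.0%, and J at 26.4% against 29.0%. I ran the same means on Wednesday's recipe with 0.34 M of G. The share came to 36.5%, which booked 31.8% of G.Q. That neighbour gave 33.9% of G.Q, with 13.8% of its G unspent and G2 at 24.8%.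

(All constants stand for no real mixture; the flask was simulated.)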